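The runs were computed with constants of no real substance, noise included.

Do not book each reagent charged as one substrate consumed: the earlier runs refuse it.

| setting | east | north-west | teal | green |
|---|---|---|---|---|
| substrate | 10 mM (fed, over 12 min) | 10 mM (fed, over 12 min) | 10 mM (fed, over 12 min) | 10 mM (fed, over 12 min) |
| reagent | 3.1 mM | 13 mM | 5.00 mM | 15.0 mM |
| remark | run made earlier | run made earlier |  |  |
| time |  |  | 3.0 h | 3.0 h |

| run | time / min | isomer of the product / % | over-reaction product / % | target / % | substrate / % |
|---|---|---|---|---|---|
| east | 12.0 | 13.0 | 0 | 7.2 | 79.0 |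
| east | 30.0 | 23.6 | 2.6 | 3.9 | 72.8 |
| east | 60.0 | 20.9 | 2.6 | 1.5 | 72.9 |
| east | 90.0 | 22.9 | 3.1 | 1.1 | 71.5 |
| east | 120 | 22.0 | 2.0 | 1.4 | 72.8 |
| north-west | 25.0 | 65.6 | 5.4 | 8.4 | 21.9 |
| north-west | 50.0 | 78.4 | 6.0 | 3.7 | 15.1 |
| north-west | 80.0 | 76.1 | 6.7 | 3.5 | 13.4 |
| north-west | 90.0 | 75.9 | 6.8 | 2.6 | 15.6 |
| north-west | 120 | 74.1 | 7.5 | 0.6 | 16.2 |

(scatter of a reading: 1 percentage point)

- which of these there is most of at the end, counted by the substrate in it, teal (substrate / target / isomer of the product / over-reaction product)
- which of these there is most of at the end, counted by the substrate in it, green (substrate / target / isomer of the product / over-reaction product)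
- the largest of these amounts at the end, in percent of the substrate charged, teal
- the largest of these amounts at the end, in percent of the substrate charged, green

Turn the time first. By hand, waiting changes little in east, whose substrate reads 72.9 % at 60.0 min and 72.8 % at 120 min, so take the mean of the last 3 readings as each run's end for substrate. But north-west's isomer of the product sinks by 4.3 percentage points between 50.0 min and 120 min. Carrying that pace to 3.0 h puts it near 70.4 %, which is 82.9 % of the substrate consumed there.

Turn the reagent next. Reckon the reagent return, the substrate consumed per reagent charged: east gives 0.890 and north-west 0.653, a fall of 0.0239 mM⁻¹. Teal charges less reagent than substrate, so reagent is its limiting reagent.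

My first round takes the nearest run's return: teal consumes 4.45 mM, green 9.79 mM. The second round puts those charges back on the line between the runs. Teal's return becomes 0.845, leaving 57.8 % substrate, more than is consumed. Green's return, extrapolated, becomes 0.605, leaving 9.18 % substrate and giving 75.3 % isomer of the product.

The forecast says substrate at 59 % (54 % to 63 %) for teal and isomer of the product at 83 % (78 % to 87 %) for green, on the ground that “excess reagent is wasted by a side loss that grows as substrate runs low or reagent stays high”. My green figure lies below it.

The flasks give substrate at 58.0 % in teal and isomer of the product at 73.7 % in green.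

    substrate + reagent ⇌ target (K = 89.0 M⁻¹, k = 0.600 M⁻¹ s⁻¹)
    substrate + reagent ⇌ isomer of the product (K = 2100 M⁻¹, k = 0.320 M⁻¹ s⁻¹)
    reagent ⇌ dormant form (K = 2.10, k = 1.40 × 10⁻⁴ s⁻¹)
    target → over-reaction product (k = 2.00 × 10⁻⁴ s⁻¹)

The returns come to 0.841 in teal and 0.579 in green. Green's 15.0 mM of reagent stands at the end as 8.68 mM consumed with substrate, 2.47 mM free and 3.85 mM dormant form. For a neighbouring flask, teal's recipe with 12 mM of reagent, the line gives a return of 0.677 and 18.7 % substrate left. That flask ends with 19.7 % substrate, a return of 0.669.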